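**Retrosynthetic overview** (azulene numbering: C1, C2 = ring CH2; C3 = C(OH)iPr; C3a = ring-fusion CH; C4 = ester carbon; C5 = CH2; C6 = C(Me)=; C7 = =CH; C8 = C=O; C8a = C–Me)
1. Late operations: the C8 ketone comes from allylic oxidation of C8H2, the 4-hydroxybenzoate from acylation of a 3,4-diol, and the C6 methyl from an ester that first serves as the activating group of a carbenoid.
2. Enabling feature: in the seven-membered ring (C3a, C4, C5, C6, C7, C8, C8a) the C6=C7 alkene and the C4 oxygen (as a C3a=C4 enol ether) flank C5H2, a cyclohepta-1,4-diene, which is the retron of a divinylcyclopropane Cope rearrangement.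
3. Key disconnection: C5–C6 and C8–C8a are made together by a rhodium-carbenoid (4+3) cycloaddition of a 2-siloxydiene (C5=C4–C3a=C8a) with a vinyldiazoacetate (C6, C7, C8), uniting the two fragments at the quaternary carbon C8a.
4. The diene comes from a β-hydroxy enone made by ozonolysis/aldol ring contraction of (S)-terpinen-4-ol, whose carbinol carbon becomes C3.
5. Ring order: five-membered ring (ring contraction), then a temporary six-membered silylene ring tying O3 to O4, then the seven-membered ring (key step); the silylene ring is removed afterwards.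

Key step: step 7

Remark (assumption): (S)-(+)-terpinen-4-ol is used in high enantiomeric purity; its carbinol configuration is carried unchanged into C3.
Convention: α is the face of the C8a methyl group (and of the C3–O bond), β the opposite face.

Step 1
Reactants: 1 (S)-(+)-terpinen-4-ol
Product: 3 (3S)-3-hydroxy-6-oxo-3-(propan-2-yl)heptanal, via ozonide 2 (not isolated)
Conditions: O3, CH2Cl2, −78 °C; then Me2S, −78 °C to rt
Reagents that add atoms: ozone, [O-][O+]=O
Why: Ozonolysis with reductive work-up cleaves the only alkene to the keto aldehyde (partly as its lactol), leaving the tertiary carbinol stereocentre untouched.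

Step 2
Reactants: 3 (3S)-3-hydroxy-6-oxo-3-(propan-2-yl)heptanal
Product: 5 (5R)-5-hydroxy-2-methyl-5-(propan-2-yl)cyclopent-1-ene-1-carbaldehyde, via aldol adduct 4 (not isolated)
Conditions: piperidine (cat.), AcOH (cat.), toluene, rt to 50 °C
Reagents that add atoms: none
Why: Enamine-mediated intramolecular aldol condensation, in which the aldehyde enamine attacks the methyl ketone (5-exo) and loss of water gives the tetrasubstituted enal, while the carbinol centre is not involved.

Step 3
Reactants: 5 (5R)-5-hydroxy-2-methyl-5-(propan-2-yl)cyclopent-1-ene-1-carbaldehyde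
Product: 6 (1R)-2-(1-hydroxyethyl)-3-methyl-1-(propan-2-yl)cyclopent-2-en-1-ol (both carbinol epimers)
Conditions: MeMgBr (2.5 equiv), THF, −78 to 0 °C
Reagents that add atoms: methylmagnesium bromide, C[Mg]Br
Why: 1,2-Grignard addition to the enal, whose β-carbon is fully substituted; the new carbinol centre is inconsequential because it is oxidised in step 4.

Step 4
Reactants: 6 (1R)-2-(1-hydroxyethyl)-3-methyl-1-(propan-2-yl)cyclopent-2-en-1-ol
Product: 7 1-[(5R)-5-hydroxy-2-methyl-5-(propan-2-yl)cyclopent-1-en-1-yl]ethan-1-one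
Conditions: MnO2, CH2Cl2, rt
Reagents that add atoms: none
Why: Chemoselective MnO2 oxidation of the secondary allylic alcohol; the tertiary alcohol cannot be oxidised.

Step 5
Reactants: 7 1-[(5R)-5-hydroxy-2-methyl-5-(propan-2-yl)cyclopent-1-en-1-yl]ethan-1-one
Product: 9 (7aR)-2,2-di-tert-butyl-5-methyl-4-methylidene-7a-(propan-2-yl)-4,6,7,7a-tetrahydrocyclopenta[d][1,3,2]dioxasiline (cyclic silylene dienol ether), via silyl triflate 8 (not isolated)
Conditions: tBu2Si(OTf)2, Et3N, CH2Cl2, 0 °C to rt
Reagents that add atoms: di-tert-butylsilyl bis(trifluoromethanesulfonate), CC(C)(C)[Si](OS(=O)(=O)C(F)(F)F)(OS(=O)(=O)C(F)(F)F)C(C)(C)C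
Why: O-silylation of the tertiary alcohol and kinetic enol silylation of the methyl ketone towards CH3 (silyl triflate/amine) close a six-membered silylene ring that holds the 2-siloxydiene s-cis; no stereocentre is formed.

Step 6
Reactants: 10 methyl but-3-enoate
Product: 11 methyl 2-diazobut-3-enoate (used freshly prepared)
Conditions: 4-acetamidobenzenesulfonyl azide, DBU, MeCN, 0 °C
Reagents that add atoms: 4-acetamidobenzenesulfonyl azide, CC(=O)Nc1ccc(cc1)S(=O)(=O)N=[N+]=[N-]
Why: Regitz diazo transfer to the α-position of the β,γ-unsaturated ester, which is activated by both the ester and the vinyl group.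

Step 7
Reactants: 9 cyclic silylene dienol ether; 11 methyl 2-diazobut-3-enoate
Product: 13 methyl (3R,8aR)-3,4-[(di-tert-butylsilanediyl)bis(oxy)]-8a-methyl-3-(propan-2-yl)-1,2,3,5,8,8a-hexahydroazulene-6-carboxylate, via divinylcyclopropane 12 (not isolated)
Conditions: Rh2(O2CCMe3)4 (1 mol %), hexane, 0 °C, slow addition of 11 (1.5 equiv); then toluene, 90 °C
Reagents that add atoms: none
Why: The divalent rhodium carbenoid from 11 cyclopropanates the only reactive alkene of 9, the exocyclic enol ether C5=C4 (the ring alkene C3a=C8a is tetrasubstituted), to give the donor–acceptor cis-divinylcyclopropane 12, which undergoes Cope rearrangement through a boat transition state, breaking C4–C6 and forming C8–C8a; the closest known reaction type is the tandem cyclopropanation/Cope rearrangement (formal (4+3) cycloaddition) of vinyldiazoacetates with 2-siloxy-1,3-dienes. The seven-membered ring is therefore closed by a [3,3] sigmatropic ring expansion of the three-membered ring (C5–C6 from the cyclopropanation, C8–C8a from the rearrangement), not by a direct cyclisation. The one new stereocentre, quaternary C8a, is set by the face of the enol ether that is cyclopropanated, because the boat transition state relays the configuration of the spiro carbon C4 to C8a; the silylene ring holds the diene s-cis and puts a tert-butyl group over the α face, so the carbenoid should add to the β face and place C8 anti to the C3 oxygen. The regiochemistry needs the carbenoid carbon at the CH2 terminus and the vinyl terminus at C8a, which the polarised enol ether secures; reaction at the carbenoid carbon instead of vinylogous attack is favoured by the electron-rich carboxylate catalyst in a hydrocarbon solvent. The cyclopropane isomer with the vinyl group trans to C3a cannot rearrange directly, but reversible opening of the donor–acceptor bond C4–C6 on heating should funnel it into the same product.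

Step 8
Reactants: 13 methyl ester cycloadduct
Product: 14 [(3R,8aR)-3,4-[(di-tert-butylsilanediyl)bis(oxy)]-8a-methyl-3-(propan-2-yl)-1,2,3,5,8,8a-hexahydroazulen-6-yl]methanol
Conditions: iBu2AlH (2.2 equiv), CH2Cl2, −78 °C
Reagents that add atoms: none
Why: 1,2-Reduction of the α,β-unsaturated ester by iBu2AlH at low temperature; the silyl enol ether and both stereocentres are unaffected.

Step 9
Reactants: 14 allylic alcohol
Product: 16 (3R,8aR)-3,4-[(di-tert-butylsilanediyl)bis(oxy)]-6,8a-dimethyl-3-(propan-2-yl)-1,2,3,5,8,8a-hexahydroazulene, via mesylate 15 (not isolated)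
Conditions: MsCl, Et3N, THF, −40 °C; then LiBHEt3, −40 to 0 °C
Reagents that add atoms: methanesulfonyl chloride, CS(=O)(=O)Cl (its atoms stay in 15 only)
Why: Mesylation followed by SN2 hydride displacement at the primary allylic carbon turns the former activating group into the C6 methyl group without moving the C6=C7 alkene.

Step 10
Reactants: 16 silylene-bridged diene
Product: 17 (3R,3aR,8aR)-3-hydroxy-6,8a-dimethyl-3-(propan-2-yl)-2,3,3a,5,8,8a-hexahydroazulen-4(1H)-one
Conditions: HF·pyridine, pyridine, THF, 0 °C to rt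
Reagents that add atoms: none
Why: Fluoride cleavage of both Si–O bonds frees the tertiary alcohol and the C4 ketone; C3a is epimerisable through the enol and should settle with H β, trans to the angular methyl group (C4 cis to the C3 hydroxyl and trans to the isopropyl group, with an O–H···O=C hydrogen bond), so both C3a epimers converge on the trans-fused ketone.

Step 11
Reactants: 17 β-hydroxy ketone
Product: 18 (3R,3aS,4S,8aR)-6,8a-dimethyl-3-(propan-2-yl)-1,2,3,3a,4,5,8,8a-octahydroazulene-3,4-diol
Conditions: Me4NBH(OAc)3, MeCN/AcOH, −30 to −20 °C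
Reagents that add atoms: none
Why: Evans–Saksena hydroxyl-directed reduction, in which the boron-bound C3 alkoxide delivers hydride intramolecularly to the C4 carbonyl from the α face (the face of the C3–O bond), giving the 1,3-anti diol with the C4 hydroxyl β.

Step 12
Reactants: 18 diol; 19 4-acetoxybenzoyl chloride
Product: 20 (3R,3aS,4S,8aR)-3-hydroxy-6,8a-dimethyl-3-(propan-2-yl)-1,2,3,3a,4,5,8,8a-octahydroazulen-4-yl 4-acetoxybenzoate
Conditions: pyridine, DMAP (cat.), CH2Cl2, 0 °C to rt
Reagents that add atoms: none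
Why: DMAP-catalysed acylation of the secondary C4 alcohol with retention; the tertiary C3 alcohol is too hindered to react.

Step 13
Reactants: 20 acetoxybenzoate
Product: 21 (3R,3aS,4S,8aS)-3-hydroxy-6,8a-dimethyl-8-oxo-3-(propan-2-yl)-1,2,3,3a,4,5,8,8a-octahydroazulen-4-yl 4-acetoxybenzoate
Conditions: Rh2(C6H10NO)4 (dirhodium tetrakis(caprolactamate), cat.), tBuOOH (70% aq., 5 equiv), K2CO3, CH2Cl2, rt
Reagents that add atoms: tert-butyl hydroperoxide, CC(C)(C)OO
Why: Radical-chain allylic C–H oxidation of a 1-methylcycloalkene to the 3-methyl-2-enone, with hydrogen abstraction at C8 (next to the C7 terminus), while C5 is deactivated by the neighbouring C4 acyloxy group; no stereocentre is touched.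

Step 14
Reactants: 21 enone acetoxybenzoate
Product: 22 (3R,3aS,4S,8aS)-3-hydroxy-6,8a-dimethyl-8-oxo-3-(propan-2-yl)-1,2,3,3a,4,5,8,8a-octahydroazulen-4-yl 4-hydroxybenzoate (target)
Conditions: K2CO3 (cat.), MeOH, 0 °C
Reagents that add atoms: none
Why: Base-catalysed methanolysis removes the aryl acetate (phenoxide leaving group) much faster than it attacks the hindered secondary benzoate, which is further deactivated once the phenoxide forms.

**Compound list**
1 | (S)-(+)-terpinen-4-ol, (1S)-4-methyl-1-(propan-2-yl)cyclohex-3-en-1-ol | CC1=CC[C@](O)(C(C)C)CC1 | starting material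
2 | ozonide (1,2,4-trioxolane) of 1 | CC12CC[C@@](O)(C(C)C)CC(OO1)O2 | intermediate
3 | (3S)-3-hydroxy-6-oxo-3-(propan-2-yl)heptanal | O=CC[C@](O)(C(C)C)CCC(C)=O | intermediate
4 | (5R)-2,5-dihydroxy-2-methyl-5-(propan-2-yl)cyclopentane-1-carbaldehyde (aldol adduct, mixture at C1 and C2) | O=CC1C(C)(O)CC[C@@]1(O)C(C)C | intermediate
5 | (5R)-5-hydroxy-2-methyl-5-(propan-2-yl)cyclopent-1-ene-1-carbaldehyde | O=CC1=C(C)CC[C@@]1(O)C(C)C | intermediate
6 | (1R)-2-(1-hydroxyethyl)-3-methyl-1-(propan-2-yl)cyclopent-2-en-1-ol (carbinol epimers) | CC(O)C1=C(C)CC[C@@]1(O)C(C)C | intermediate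
7 | 1-[(5R)-5-hydroxy-2-methyl-5-(propan-2-yl)cyclopent-1-en-1-yl]ethan-1-one | CC(=O)C1=C(C)CC[C@@]1(O)C(C)C | intermediate
8 | tertiary O-[di-tert-butyl(trifluoromethanesulfonyloxy)silyl] ether of 7 | CC(=O)C1=C(C)CC[C@@]1(O[Si](OS(=O)(=O)C(F)(F)F)(C(C)(C)C)C(C)(C)C)C(C)C | intermediate
9 | (7aR)-2,2-di-tert-butyl-5-methyl-4-methylidene-7a-(propan-2-yl)-4,6,7,7a-tetrahydrocyclopenta[d][1,3,2]dioxasiline | C=C1O[Si](C(C)(C)C)(C(C)(C)C)O[C@@]2(C(C)C)CCC(C)=C12 | intermediate
10 | methyl but-3-enoate | COC(=O)CC=C | starting material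
11 | methyl 2-diazobut-3-enoate | COC(=O)C(=[N+]=[N-])C=C | intermediate
12 | spiro donor–acceptor cis-divinylcyclopropane (cyclopropane C4–C5–C6 on the β face, vinyl cis to C3a, ester cis to O4) | COC(=O)[C@]1(C=C)C[C@]12O[Si](C(C)(C)C)(C(C)(C)C)O[C@@]3(C(C)C)CCC(C)=C23 | intermediate
13 | methyl (3R,8aR)-3,4-[(di-tert-butylsilanediyl)bis(oxy)]-8a-methyl-3-(propan-2-yl)-1,2,3,5,8,8a-hexahydroazulene-6-carboxylate | COC(=O)C1=CC[C@@]2(C)CC[C@]3(C(C)C)O[Si](C(C)(C)C)(C(C)(C)C)OC(=C23)C1 | intermediate
14 | [(3R,8aR)-3,4-[(di-tert-butylsilanediyl)bis(oxy)]-8a-methyl-3-(propan-2-yl)-1,2,3,5,8,8a-hexahydroazulen-6-yl]methanol | OCC1=CC[C@@]2(C)CC[C@]3(C(C)C)O[Si](C(C)(C)C)(C(C)(C)C)OC(=C23)C1 | intermediate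
15 | methanesulfonate of 14 | CS(=O)(=O)OCC1=CC[C@@]2(C)CC[C@]3(C(C)C)O[Si](C(C)(C)C)(C(C)(C)C)OC(=C23)C1 | intermediate
16 | (3R,8aR)-3,4-[(di-tert-butylsilanediyl)bis(oxy)]-6,8a-dimethyl-3-(propan-2-yl)-1,2,3,5,8,8a-hexahydroazulene | CC1=CC[C@@]2(C)CC[C@]3(C(C)C)O[Si](C(C)(C)C)(C(C)(C)C)OC(=C23)C1 | intermediate
17 | (3R,3aR,8aR)-3-hydroxy-6,8a-dimethyl-3-(propan-2-yl)-2,3,3a,5,8,8a-hexahydroazulen-4(1H)-one | CC1=CC[C@@]2(C)CC[C@@](O)(C(C)C)[C@@H]2C(=O)C1 | intermediate
18 | (3R,3aS,4S,8aR)-6,8a-dimethyl-3-(propan-2-yl)-1,2,3,3a,4,5,8,8a-octahydroazulene-3,4-diol | CC1=CC[C@@]2(C)CC[C@@](O)(C(C)C)[C@@H]2[C@@H](O)C1 | intermediate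
19 | 4-acetoxybenzoyl chloride | CC(=O)Oc1ccc(cc1)C(Cl)=O | starting material
20 | (3R,3aS,4S,8aR)-3-hydroxy-6,8a-dimethyl-3-(propan-2-yl)-1,2,3,3a,4,5,8,8a-octahydroazulen-4-yl 4-acetoxybenzoate | CC1=CC[C@@]2(C)CC[C@@](O)(C(C)C)[C@@H]2[C@@H](OC(=O)c2ccc(OC(C)=O)cc2)C1 | intermediate
21 | (3R,3aS,4S,8aS)-3-hydroxy-6,8a-dimethyl-8-oxo-3-(propan-2-yl)-1,2,3,3a,4,5,8,8a-octahydroazulen-4-yl 4-acetoxybenzoate | CC1=CC(=O)[C@@]2(C)CC[C@@](O)(C(C)C)[C@@H]2[C@@H](OC(=O)c2ccc(OC(C)=O)cc2)C1 | intermediate
22 | (3R,3aS,4S,8aS)-3-hydroxy-6,8a-dimethyl-8-oxo-3-(propan-2-yl)-1,2,3,3a,4,5,8,8a-octahydroazulen-4-yl 4-hydroxybenzoate | CC1=CC(=O)[C@@]2(C)CC[C@@](O)(C(C)C)[C@@H]2[C@@H](OC(=O)c2ccc(O)cc2)C1 | target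

**Step count and risks**
Total steps: 14. Longest linear sequence: 13 (steps 1–5 and 7–14; step 6 is a one-step branch).

Step 7 is the riskiest. The carbenoid may add to the α face of the enol ether (poor facial selectivity, since the β face also carries the isopropyl group). The donor–acceptor cyclopropane may open heterolytically or the carbenoid may react at its vinylogous position instead of rearranging. The Cope rearrangement may be slow because the ring alkene carries a Z-methyl group. The fallback builds the ring stepwise with known chemistry; it sets out from enal 5 and comes back at ketone 17. 2-Methylallylmagnesium chloride (THF, −78 °C) adds to 5 to give the dienyl carbinol (1R)-2-(1-hydroxy-3-methylbut-3-en-1-yl)-3-methyl-1-(propan-2-yl)cyclopent-2-en-1-ol F1. MnO2 oxidises it to the β,γ-unsaturated ketone 1-[(5R)-5-hydroxy-2-methyl-5-(propan-2-yl)cyclopent-1-en-1-yl]-3-methylbut-3-en-1-one F2. A Hosomi–Sakurai conjugate allylation (allyltrimethylsilane, TiCl4, CH2Cl2, −78 °C) of the titanium-chelated β-alkoxy enone should build C8a anti to the chelated oxygen and give the allyl ketone 1-[2-allyl-5-hydroxy-2-methyl-5-(propan-2-yl)cyclopentyl]-3-methylbut-3-en-1-one F3. Ring-closing metathesis with the second-generation Grubbs catalyst (CH2Cl2, 40 °C) then forms C6=C7 and gives 17.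

Step 13 may suffer from hydrogen abstraction at C5 or at the C6 methyl group (poor regioselectivity) or from over-oxidation. The fallback installs the oxygen by transposition; it sets out from 20 and comes back at 21. A Schenck ene reaction with singlet oxygen (O2, hν, tetraphenylporphyrin, CH2Cl2, 0 °C; then PPh3) moves the alkene to C7=C8 and gives the C6 tertiary allylic alcohol F4 (either C6 epimer serves). A Babler–Dauben oxidative transposition with pyridinium chlorochromate, [C5H5NH][CrO3Cl], in CH2Cl2 then gives 21.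

Step 11 may fail if the hindered tertiary hydroxyl does not bind boron, so that hydride arrives externally with poor facial selectivity; acid-promoted dehydration of the β-hydroxy ketone is a second hazard. The fallback uses inversion instead of retention; it sets out from 17 and comes back at 20. A Narasaka–Prasad reduction (Et2BOMe, NaBH4, THF/MeOH, −78 °C; external hydride on the boron chelate) gives the 1,3-syn diol (3R,3aS,4R,8aR)-6,8a-dimethyl-3-(propan-2-yl)-1,2,3,3a,4,5,8,8a-octahydroazulene-3,4-diol F5. Mitsunobu esterification with 4-acetoxybenzoic acid (PPh3, diisopropyl azodicarboxylate, toluene) inverts C4 and gives 20.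

**Further compounds**
F1 | step 7 | (1R)-2-(1-hydroxy-3-methylbut-3-en-1-yl)-3-methyl-1-(propan-2-yl)cyclopent-2-en-1-ol (carbinol epimers) | OC(CC(C)=C)C1=C(C)CC[C@@]1(O)C(C)C
F2 | step 7 | 1-[(5R)-5-hydroxy-2-methyl-5-(propan-2-yl)cyclopent-1-en-1-yl]-3-methylbut-3-en-1-one | O=C(CC(C)=C)C1=C(C)CC[C@@]1(O)C(C)C
F3 | step 7 | 1-[2-allyl-5-hydroxy-2-methyl-5-(propan-2-yl)cyclopentyl]-3-methylbut-3-en-1-one, configured as C8a, C3a and C3 of 17 | C=CC[C@@]1(C)CC[C@@](O)(C(C)C)[C@@H]1C(=O)CC(C)=C
F4 | step 13 | (3R,3aS,4S,8aR)-3,6-dihydroxy-6,8a-dimethyl-3-(propan-2-yl)-1,2,3,3a,4,5,6,8a-octahydroazulen-4-yl 4-acetoxybenzoate (either C6 epimer) | CC1(O)C=C[C@@]2(C)CC[C@@](O)(C(C)C)[C@@H]2[C@@H](OC(=O)c2ccc(OC(C)=O)cc2)C1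
F5 | step 11 | (3R,3aS,4R,8aR)-6,8a-dimethyl-3-(propan-2-yl)-1,2,3,3a,4,5,8,8a-octahydroazulene-3,4-diol | CC1=CC[C@@]2(C)CC[C@@](O)(C(C)C)[C@@H]2[C@H](O)C1
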